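## Structural features

- The target is a (2S)-flavanone. Rings A and C form a chroman-4-one fused at C4a–C8a, and ring B hangs on C2.
- Ring A is substituted on four adjacent carbons: C4a carries the C4 carbonyl, C8a carries O1, C8 carries a (2R)-2-hydroxy-3-methylbut-3-enyl chain, and C7 carries a free hydroxyl. Ring B is a 4′-hydroxyphenyl group flanked by prenyl groups at C3′ and C5′.
- The two stereocentres, C2 and the side-chain carbinol, are separated by O1, C8a, C8 and a benzylic CH2. Neither can steer the other, so each must be set independently.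
- Fragile points:
  - C2 is a benzylic aryl ether β to the ketone and epimerises through retro-oxa-Michael opening to the chalcone once phenoxides are present.
  - The ortho-prenyl phenol of ring B closes to a chroman under acid.
  - The secondary allylic alcohol beside the isopropenyl group can ionise or cyclise onto the 7-OH under acid.
  - Four C=C bonds rule out hydrogenation and unselective oxidation.
- The real difficulty is that the C8 chain is an oxidised, transposed prenyl group next to two intact prenyl groups, so a late ene reaction or dihydroxylation cannot tell them apart. The chain also sits between two oxygens on a crowded arene, where electrophilic substitution is not regioselective.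
- The key step exploits the sequence C7–O, C8–alkyl, C8a–O, C4a–acyl around ring A. This is the pattern that a vinylketene and a siloxyalkyne assemble as a 3-siloxy-2-alkyl salicylate, with the chain and its carbinol arriving ready-made on the alkyne.

## Logic of the disconnections

**29 to 28.** The three O–H bonds of 29 are traced back to three O–Si bonds. All hydroxyls then share one class of protecting group and a single fluoride step ends the route. The forward step must be buffered so that no phenoxide opens ring C and scrambles C2.

**28 to 21 and 27.** The C2–C1′ bond is cut. This separates ring B completely and turns C2 into the β-carbon of an enone, so the stereocentre and the aryl bond are made in one catalyst-controlled conjugate addition under base-free conditions. The forward step needs facial control by the ligand alone and a catalyst that ignores three isolated alkenes.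

**27 to 24, 23 and 22.** The C–B bond, the O–Si bond and the two aryl–prenyl bonds are cut in turn, arriving at 22. The para bromine blocks the para position during C-prenylation and later becomes boron. The forward demand is ortho-C- over O-alkylation.

**21 to 19.** O1–C2 and C2–C3 are cut, removing C2 as a one-carbon unit that is introduced through enaminone 20. The gain is a simple aryl methyl ketone. The forward step needs a free C8a hydroxyl beside the acetyl group, which the key step supplies.

**19 to 17.** The C3–C4 bond is cut, so C3 comes from a methyl nucleophile and C4 from the ester carbon of 17. The demand is mono-addition to the ester.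

**17 to 13 and 9 (key step).** C8–C8a, C6–C7 and C4a–C8a are cut, dissolving ring A. The arene becomes a five-carbon diazo enone (through vinylketene 14) and a two-carbon ynol ether that already holds the chain, the carbinol and the C7 oxygen. The forward cascade must join the ketene carbon to the chain-bearing alkyne carbon.

**13 to 11 and 10.** The C5=N2 unit is cut back to the methyl group of 10, by way of the silyl dienol ether 11 and the trifluoroacetyl-activated 12. Entry through an acid chloride and diazomethane is set aside: diazomethane is an explosion and toxicity hazard and is itself a dipole toward the fumarate-type double bond. The forward demand is that no strongly basic enolate exists beside the acceptor alkene.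

**9 to 6.** The ynol C–C bond between the former ester carbon and the new oxygen-bearing carbon is cut (Kowalski homologation through 7 and 8). The gain is a plain β-silyloxy ester. The demand is addition to the ester faster than α-deprotonation.

**6 to 5, 4, 1 and 2.** The O–Si bond, the auxiliary ester bond and finally the C2–C3 bond of the pentenoate (acetate aldol) are cut. The only stereocentre of this fragment is set on 2 by the auxiliary in 1. The demand is Re-face addition to the aldehyde.

## Other disconnections considered

**Alternative 1:** The cut runs through ring A at C4a–C5 and C8–C8a, so ring A would be grown onto a finished, enantiopure ring C.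

- Forward step: the enol-ether double bond of iodo-dihydropyranone A1 would act as dienophile toward the 4-substituted siloxydiene A2 in a [4+2] cycloaddition. Loss of HI and methanol and hydrolysis of the silyl enol ether would aromatise the adduct to flavanone A3 with the 7-OH free.
- In favour: the whole flavanone skeleton appears in one convergent operation, the oxygen pattern follows from the polarity of the diene, and only deprotection would remain.
- Against:
  - The dienophile is a vinylogous ester crowded further by iodine, and A2 carries its chain on the bond-forming terminus. The cycloaddition would probably need Lewis acid, heat or pressure, which threaten the benzylic C2–O bond (para-oxygenated aryl, retro-oxa-Michael), the acetal and the silyl ethers.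
  - A2 would have to be made by enolising a ketone toward a carbon whose neighbour bears the silyloxy group, where β-elimination competes.
  - The 4′-O-MOM group would need acid for removal, next to two ortho-prenyl groups and an allylic alcohol.
- Comparison:
  - Structure: the plans are equals. Both build ring A from acyclic pieces and bring the carbinol in on a small chiral fragment without oxidising a prenyl group.
  - Mechanism: both rely on donor-controlled pericyclic regiochemistry. The ketene cascade of the chosen plan runs on an electronically matched pair without additive, whereas this cycloaddition is mismatched and C2 must survive it.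
  - Step economy: after the key step the alternative is better (deprotection only, against four steps). A1 and A2 would each need several steps, so the totals should be similar.

**Alternative 2:** The cut removes C4 as a one-carbon unit and breaks C4a–C4, C4–C3 and O1–C2, leaving iodophenol A4, carbon monoxide A5 and arylalkyne A6.

- Forward step: PdCl2(PPh3)2 in diethylamine would effect carbonylative coupling and amine-mediated 6-endo closure to flavone A7. The C2=C3 bond would then have to be reduced enantioselectively.
- In favour: three bonds and ring C in one step by well-established divalent palladium/zerovalent palladium chemistry, from two fragments of similar size.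
- Against:
  - A7 has no stereocentre at C2, and an enantioselective 1,4-reduction of a 2-aryl chromone beside three other C=C bonds is not dependable.
  - A4 is itself the contiguously substituted ring A with the chiral chain between two oxygens, so the cut leaves the hardest part of the problem unanswered.
  - Pressurised A5 and two acid-labile MOM groups add practical burdens.
- Comparison:
  - Step economy: for ring C the alternative is better (one step instead of steps 8, 9 and 13).
  - Mechanism: the bond-forming chemistry is at least the equal of the chosen plan in robustness. The chosen plan, however, creates the C2–aryl bond and the stereocentre in the same catalyst-controlled event, while the alternative defers the stereocentre to an extra, uncertain reduction.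
  - Structure: the alternative is weaker, because ring A is presupposed and not made.

**Alternative 3:** The cut is the single bond C2–C3.

- Forward step: the diazomethyl ketone A8, whose C8a oxygen carries the ring B benzyl group, would be decomposed by Rh2(PTTL)4 (enantiomer chosen for 2S). The carbenoid carbon would insert into one of the two enantiotopic benzylic C–H bonds next to O1, closing ring C and creating C2 in the tris-silyl ether A9.
- In favour: ring closure and stereocentre in one catalytic step, uniform silyl protection, a simple O-benzylation to join the rings, and a single deprotection to finish.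
- Against:
  - An acceptor-only carbenoid is indiscriminate. Attack of the ether oxygen (five-membered oxonium ylide, then benzyl shift to a benzofuranone), cyclopropanation of the prenyl and isopropenyl double bonds, and the general preference for five- over six-membered insertion would all compete.
  - Enantiocontrol with such carbenoids is usually modest.
  - A8 again presupposes the substituted ring A.
- Comparison:
  - Step economy: late in the route the alternative is the equal of the chosen plan (each ends with one desilylation), and it is better in needing neither a boronic acid nor a chromone.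
  - Mechanism: both plans pass through a diazomethyl ketone. The chosen plan is safer, because the Wolff rearrangement turns the diazo ketone into a ketene without a metal carbenoid that could attack the alkenes.
  - Structure: the alternative leaves ring A to be made by other means.

Key step: step 7

Remark: read from the target, the side-chain carbinol is R and C2 is S. The key-step partners 13 and 9 and the product 17 agree with this in constitution and configuration, so none of these structures needed correction. The improvement lies in how 13 is reached and used: diazomethane-free, made and used as a cold solution, and added slowly in the key step.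

Remark: (R)-HYTRA, methyl (E)-4-oxopent-2-enoate, 2-(trimethylsilyloxy)buta-1,3-diene, 4-acetamidobenzenesulfonyl azide and (R)-t-BuPyOx are taken to be purchasable. The sense of induction of the auxiliary in step 1 and of the ligand in step 13 is assigned by analogy with their accepted models and has not been verified for these substrates.

## Route

Step 1
Reactants: 1 (R)-2-hydroxy-1,2,2-triphenylethyl acetate [(R)-HYTRA]; 2 methacrolein (2-methylprop-2-enal)
Product: 4 (R)-2-hydroxy-1,2,2-triphenylethyl (R)-3-hydroxy-4-methylpent-4-enoate, via dilithium enolate 3 (not isolated)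
Conditions: LiN(i-Pr)2 (2.1 equiv), THF, −78 → 0 °C; then 2, THF/2-methylbutane, −125 °C; aq. NH4Cl
Reagents that add atoms: none
Why: HYTRA acetate aldol addition: the doubly lithiated acetate 3 should add to the Re face of the aldehyde under control of the triphenylglycol auxiliary, which for methacrolein means the R carbinol (the same topicity as with other α-branched aldehydes); the adduct is crystalline, so its diastereomeric purity can be raised by recrystallisation.

Step 2
Reactants: 4 (R)-2-hydroxy-1,2,2-triphenylethyl (R)-3-hydroxy-4-methylpent-4-enoate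
Product: 5 methyl (R)-3-hydroxy-4-methylpent-4-enoate
Conditions: K2CO3 (cat.), MeOH, 0 °C → rt
Reagents that add atoms: methanol, CO
Why: Base-catalysed transesterification releases the auxiliary diol for recovery; the mild carbonate is chosen to avoid retro-aldol cleavage and dehydration of the β-hydroxy ester, so the carbinol stays R.

Step 3
Reactants: 5 methyl (R)-3-hydroxy-4-methylpent-4-enoate
Product: 6 methyl (R)-3-(tert-butyldimethylsilyloxy)-4-methylpent-4-enoate
Conditions: t-BuMe2SiCl, imidazole, DMF, rt
Reagents that add atoms: tert-butyldimethylsilyl chloride, CC(C)(C)[Si](C)(C)Cl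
Why: Standard silylation of a secondary allylic alcohol; the ether must survive organolithium bases, light, heat and weak acid and leave with fluoride at the end.

Step 4
Reactants: 6 methyl (R)-3-(tert-butyldimethylsilyloxy)-4-methylpent-4-enoate
Product: 9 tert-butyldimethyl{[(3R)-2-methyl-6-(triisopropylsilyloxy)hex-1-en-5-yn-3-yl]oxy}silane, via lithium dibromoenolate 7 (not isolated), via lithium ynolate 8 (not isolated)
Conditions: CH2Br2, lithium 2,2,6,6-tetramethylpiperidide, THF, −78 °C; then 6; LiN(SiMe3)2; n-BuLi, −78 → 25 °C; then i-Pr3SiCl, 0 °C → rt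
Reagents that add atoms: dibromomethane, BrCBr; triisopropylsilyl chloride, CC(C)[Si](Cl)(C(C)C)C(C)C
Why: Kowalski ester homologation stopped at the ynolate: dibromomethyllithium adds to the ester, the dibromo ketone is held as enolate 7, bromine–lithium exchange triggers 1,2-shift of the alkyl group to ynolate 8, and the bulky silyl chloride traps it on oxygen. The silyloxy group is β to the ester carbon but γ to the ynolate carbon, and addition at −78 °C is counted on to outrun α-deprotonation and loss of silanolate; the stereocentre is not involved.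

Step 5
Reactants: 10 methyl (E)-4-oxopent-2-enoate
Product: 11 methyl (E)-4-(trimethylsilyloxy)penta-2,4-dienoate
Conditions: Me3SiOTf, Et3N, CH2Cl2, 0 °C; pentane, filtration, used crude
Reagents that add atoms: trimethylsilyl trifluoromethanesulfonate, C[Si](C)(C)OS(=O)(=O)C(F)(F)F
Why: Soft enolisation: silylation of the ketone oxygen and deprotonation of the methyl group by the amine give the 2-siloxydiene without a strongly basic enolate that would add to the acceptor alkene; the E enoate is untouched.

Step 6
Reactants: 11 methyl (E)-4-(trimethylsilyloxy)penta-2,4-dienoate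
Product: 13 methyl (E)-5-diazo-4-oxopent-2-enoate, via trifluoroacetyl diketone 12 (not isolated)
Conditions: (CF3CO)2O, CH2Cl2, −78 → 0 °C, evaporate; then 4-acetamidobenzenesulfonyl azide, Et3N, H2O (1 equiv), MeCN, 0 °C → rt, dark; kept as a cold solution
Reagents that add atoms: 4-acetamidobenzenesulfonyl azide, CC(=O)Nc1ccc(cc1)S(=O)(=O)N=[N+]=[N-]
Why: C-Trifluoroacetylation of the silyl dienol ether at its terminal carbon gives the activated 1,3-diketone 12, and detrifluoroacetylative diazo transfer then installs the diazo group while water and amine cleave the trifluoroacetyl group. The sequence avoids diazomethane, which is hazardous and would also add as a dipole to the fumarate-type double bond, and the only anion formed is a stabilised diketonate.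

Step 7
Reactants: 13 methyl (E)-5-diazo-4-oxopent-2-enoate; 9 tert-butyldimethyl{[(3R)-2-methyl-6-(triisopropylsilyloxy)hex-1-en-5-yn-3-yl]oxy}silane
Product: 17 methyl 3-[(2R)-2-(tert-butyldimethylsilyloxy)-3-methylbut-3-enyl]-2-hydroxy-4-(triisopropylsilyloxy)benzoate, via vinylketene 14 (not isolated), via vinylcyclobutenone 15 (not isolated), via dienylketene 16 (not isolated)
Conditions: hν (medium-pressure Hg lamp, Pyrex filter), ClCH2CH2Cl, 20 °C, 13 (1.5 equiv) added over several hours to 9; then 80 °C
Reagents that add atoms: none
Why: Irradiation of 13 should expel N2 with 1,2-shift of the alkenyl group (photochemical Wolff rearrangement) to give vinylketene 14, whose electrophilic ketene carbon is attacked by the alkyl-bearing carbon of the electron-rich siloxyalkyne 9 in a regiospecific [2+2] cycloaddition to the 4-alkenyl-3-siloxycyclobutenone 15 (C8–C8a and C6–C7 formed). Under the light and the final heating 15 should open by 4π-electrocyclic cleavage of its C8a–C6 bond to dienylketene 16, which closes ring A by a thermal disrotatory 6π-electrocyclisation (C4a–C8a) to a cyclohexa-2,4-dienone that tautomerises to phenol 17. The closest known reaction type is the Danheiser benzannulation in its diazo-ketone variant with triisopropylsilyl ynol ethers, which gives resorcinol monosilyl ethers; the ester-bearing diazo enone is a new substrate for it, not a new reaction. No stereocentre is created and the silyl-protected carbinol is not touched, so its R configuration is carried through. The step needs the regiochemistry that joins the ketene carbon to the chain-bearing alkyne carbon, and the oxygen lone pair of the ynol ether, which makes that carbon the nucleophilic one, secures it; the same polarity leaves the C8a oxygen free and the C7 oxygen silylated. Chemoselectivity for the alkyne over the isopropenyl group rests on the much higher nucleophilicity of the ynol ether toward ketenes. Slow addition of 13 keeps its stationary concentration low and so disfavours dipolar addition of the diazo group to the acceptor double bond of a second molecule.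

Step 8
Reactants: 17 methyl 3-[(2R)-2-(tert-butyldimethylsilyloxy)-3-methylbut-3-enyl]-2-hydroxy-4-(triisopropylsilyloxy)benzoate
Product: 19 1-{3-[(2R)-2-(tert-butyldimethylsilyloxy)-3-methylbut-3-enyl]-2-hydroxy-4-(triisopropylsilyloxy)phenyl}ethan-1-one, via silylmethyl ketone 18 (not isolated)
Conditions: Me3SiCH2Li (3.5 equiv), THF/pentane, −78 → 0 °C; then MeOH, rt
Reagents that add atoms: (trimethylsilyl)methyllithium, [Li]C[Si](C)(C)C
Why: After deprotonation of the phenol the silylmethyl lithium reagent adds to the ester to give the α-silyl ketone 18, which is enolised at once by further reagent and so shielded from a second addition; methanolysis of the C–Si bond on quench reveals the methyl ketone. This is the known one-step conversion of esters into methyl ketones.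

Step 9
Reactants: 19 1-{3-[(2R)-2-(tert-butyldimethylsilyloxy)-3-methylbut-3-enyl]-2-hydroxy-4-(triisopropylsilyloxy)phenyl}ethan-1-one
Product: 21 8-[(2R)-2-(tert-butyldimethylsilyloxy)-3-methylbut-3-enyl]-7-(triisopropylsilyloxy)-4H-chromen-4-one, via enaminone 20 (not isolated)
Conditions: Me2NCH(OMe)2, PhMe, 90 °C; then AcOH, PhMe, 80 °C
Reagents that add atoms: N,N-dimethylformamide dimethyl acetal, COC(OC)N(C)C
Why: Condensation of the methyl ketone with the amide acetal gives enaminone 20; the hydrogen-bonded C8a phenol then adds to the β-carbon and dimethylamine is expelled under weak acid (6-endo addition–elimination), conditions mild enough for both silyl ethers.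

Step 10
Reactants: 22 4-bromophenol
Product: 23 4-bromo-2,6-bis(3-methylbut-2-enyl)phenol
Conditions: NaH (2.2 equiv), prenyl bromide (2.2 equiv), PhMe, 0 °C → rt
Reagents that add atoms: 1-bromo-3-methylbut-2-ene (prenyl bromide), CC(C)=CCBr
Why: ortho-C-Alkylation of a sodium phenoxide in a non-polar medium: the tight ion pair shields oxygen and directs the allylic halide to the ortho carbons, and the para bromine leaves only the two ortho sites, so two rounds should give the 2,6-diprenyl phenol.

Step 11
Reactants: 23 4-bromo-2,6-bis(3-methylbut-2-enyl)phenol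
Product: 24 [4-bromo-2,6-bis(3-methylbut-2-enyl)phenoxy](tert-butyl)dimethylsilane
Conditions: t-BuMe2SiOTf, 2,6-lutidine, CH2Cl2, 0 °C → rt
Reagents that add atoms: tert-butyldimethylsilyl trifluoromethanesulfonate, CC(C)(C)[Si](C)(C)OS(=O)(=O)C(F)(F)F
Why: The silyl triflate is used because the phenol is flanked by two ortho substituents; the silyl ether matches those on ring A, so one fluoride step can end the synthesis.

Step 12
Reactants: 24 [4-bromo-2,6-bis(3-methylbut-2-enyl)phenoxy](tert-butyl)dimethylsilane
Product: 27 [4-(tert-butyldimethylsilyloxy)-3,5-bis(3-methylbut-2-enyl)phenyl]boronic acid, via aryllithium 25 (not isolated), via lithium triisopropoxyborate 26 (not isolated)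
Conditions: n-BuLi, THF, −78 °C; B(Oi-Pr)3, −78 °C → rt; 1 M HCl, 0 °C
Reagents that add atoms: triisopropyl borate, CC(C)OB(OC(C)C)OC(C)C; water, O
Why: Bromine–lithium exchange at −78 °C is faster than deprotonation of the benzylic–allylic CH2 groups; the aryllithium is trapped by the borate and the ate complex is hydrolysed briefly to the boronic acid, the hindered aryl silyl ether being expected to withstand the cold dilute acid.

Step 13
Reactants: 21 8-[(2R)-2-(tert-butyldimethylsilyloxy)-3-methylbut-3-enyl]-7-(triisopropylsilyloxy)-4H-chromen-4-one; 27 [4-(tert-butyldimethylsilyloxy)-3,5-bis(3-methylbut-2-enyl)phenyl]boronic acid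
Product: 28 (2S)-2-[4-(tert-butyldimethylsilyloxy)-3,5-bis(3-methylbut-2-enyl)phenyl]-8-[(2R)-2-(tert-butyldimethylsilyloxy)-3-methylbut-3-enyl]-7-(triisopropylsilyloxy)chroman-4-one
Conditions: Pd(OCOCF3)2 (10 mol %), (R)-t-BuPyOx (12 mol %), NH4PF6 (30 mol %), H2O (5 equiv), ClCH2CH2Cl, 50 °C, 27 (2 equiv)
Reagents that add atoms: none
Why: Palladium-catalysed asymmetric conjugate addition of an arylboronic acid to a chromone: transmetalation gives a cationic aryl–palladium species on the pyridine-oxazoline ligand, enantioface-selective insertion of the C2=C3 bond follows, and water protonates the palladium enolate under base-free conditions that do not open ring C. The (R)-ligand is chosen because, by the steric model accepted for this catalyst with cyclic enones, it should deliver the aryl group to the Re face of C2 and so give 2S; the distant R carbinol is a spectator, so the step is catalyst-controlled, and unactivated tri- and 1,1-disubstituted alkenes are poor partners for the aryl–palladium species.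

Step 14
Reactants: 28 (2S)-2-[4-(tert-butyldimethylsilyloxy)-3,5-bis(3-methylbut-2-enyl)phenyl]-8-[(2R)-2-(tert-butyldimethylsilyloxy)-3-methylbut-3-enyl]-7-(triisopropylsilyloxy)chroman-4-one
Product: 29 (2S)-7-hydroxy-2-[4-hydroxy-3,5-bis(3-methylbut-2-enyl)phenyl]-8-[(2R)-2-hydroxy-3-methylbut-3-enyl]chroman-4-one (CNP0127055.2)
Conditions: Bu4NF, AcOH (1:1, excess), THF, 0 → 40 °C
Reagents that add atoms: none
Why: Fluoride cleaves the two aryl silyl ethers quickly and the secondary alkyl silyl ether more slowly; buffering with acetic acid keeps the liberated phenols protonated, so the flavanone should not open by retro-oxa-Michael reaction and C2 stays S, while the near-neutral medium spares the allylic alcohol and the ortho-prenyl phenol.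

## Compound list

1 | (R)-2-hydroxy-1,2,2-triphenylethyl acetate [(R)-HYTRA] | CC(=O)O[C@H](c1ccccc1)C(O)(c1ccccc1)c1ccccc1 | starting material
2 | methacrolein (2-methylprop-2-enal) | C=C(C)C=O | starting material
3 | dilithium enolate-alkoxide of 1 | [Li+].[Li+].C=C([O-])O[C@H](c1ccccc1)C([O-])(c1ccccc1)c1ccccc1 | intermediate (not isolated)
4 | (R)-2-hydroxy-1,2,2-triphenylethyl (R)-3-hydroxy-4-methylpent-4-enoate | C=C(C)[C@H](O)CC(=O)O[C@H](c1ccccc1)C(O)(c1ccccc1)c1ccccc1 | intermediate
5 | methyl (R)-3-hydroxy-4-methylpent-4-enoate | C=C(C)[C@H](O)CC(=O)OC | intermediate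
6 | methyl (R)-3-(tert-butyldimethylsilyloxy)-4-methylpent-4-enoate | C=C(C)[C@H](O[Si](C)(C)C(C)(C)C)CC(=O)OC | intermediate
7 | lithium (4R)-1,1-dibromo-4-(tert-butyldimethylsilyloxy)-5-methylhexa-1,5-dien-2-olate | [Li+].[O-]C(=C(Br)Br)C[C@@H](O[Si](C)(C)C(C)(C)C)C(C)=C | intermediate (not isolated)
8 | lithium (4R)-4-(tert-butyldimethylsilyloxy)-5-methylhex-5-en-1-yn-1-olate | [Li+].[O-]C#CC[C@@H](O[Si](C)(C)C(C)(C)C)C(C)=C | intermediate (not isolated)
9 | tert-butyldimethyl{[(3R)-2-methyl-6-(triisopropylsilyloxy)hex-1-en-5-yn-3-yl]oxy}silane | C=C(C)[C@H](O[Si](C)(C)C(C)(C)C)CC#CO[Si](C(C)C)(C(C)C)C(C)C | intermediate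
10 | methyl (E)-4-oxopent-2-enoate | COC(=O)/C=C/C(C)=O | starting material
11 | methyl (E)-4-(trimethylsilyloxy)penta-2,4-dienoate | COC(=O)/C=C/C(=C)O[Si](C)(C)C | intermediate
12 | methyl (E)-7,7,7-trifluoro-4,6-dioxohept-2-enoate | COC(=O)/C=C/C(=O)CC(=O)C(F)(F)F | intermediate (not isolated)
13 | methyl (E)-5-diazo-4-oxopent-2-enoate | COC(=O)/C=C/C(=O)C=[N+]=[N-] | intermediate
14 | methyl (E)-5-oxopenta-2,4-dienoate (vinylketene) | COC(=O)/C=C/C=C=O | intermediate (not isolated)
15 | methyl (E)-3-{3-[(2R)-2-(tert-butyldimethylsilyloxy)-3-methylbut-3-enyl]-4-oxo-2-(triisopropylsilyloxy)cyclobut-2-en-1-yl}prop-2-enoate | COC(=O)/C=C/C1C(=O)C(C[C@@H](O[Si](C)(C)C(C)(C)C)C(C)=C)=C1O[Si](C(C)C)(C(C)C)C(C)C | intermediate (not isolated)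
16 | methyl (2E,4E)-6-[(2R)-2-(tert-butyldimethylsilyloxy)-3-methylbut-3-enyl]-7-oxo-5-(triisopropylsilyloxy)hepta-2,4,6-trienoate (dienylketene) | COC(=O)/C=C/C=C(/O[Si](C(C)C)(C(C)C)C(C)C)\C(=C=O)C[C@@H](O[Si](C)(C)C(C)(C)C)C(C)=C | intermediate (not isolated)
17 | methyl 3-[(2R)-2-(tert-butyldimethylsilyloxy)-3-methylbut-3-enyl]-2-hydroxy-4-(triisopropylsilyloxy)benzoate | C=C(C)[C@H](O[Si](C)(C)C(C)(C)C)Cc1c(O[Si](C(C)C)(C(C)C)C(C)C)ccc(C(=O)OC)c1O | intermediate
18 | 1-{3-[(2R)-2-(tert-butyldimethylsilyloxy)-3-methylbut-3-enyl]-2-hydroxy-4-(triisopropylsilyloxy)phenyl}-2-(trimethylsilyl)ethan-1-one | C=C(C)[C@H](O[Si](C)(C)C(C)(C)C)Cc1c(O[Si](C(C)C)(C(C)C)C(C)C)ccc(C(=O)C[Si](C)(C)C)c1O | intermediate (not isolated)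
19 | 1-{3-[(2R)-2-(tert-butyldimethylsilyloxy)-3-methylbut-3-enyl]-2-hydroxy-4-(triisopropylsilyloxy)phenyl}ethan-1-one | C=C(C)[C@H](O[Si](C)(C)C(C)(C)C)Cc1c(O[Si](C(C)C)(C(C)C)C(C)C)ccc(C(C)=O)c1O | intermediate
20 | (E)-1-{3-[(2R)-2-(tert-butyldimethylsilyloxy)-3-methylbut-3-enyl]-2-hydroxy-4-(triisopropylsilyloxy)phenyl}-3-(dimethylamino)prop-2-en-1-one | C=C(C)[C@H](O[Si](C)(C)C(C)(C)C)Cc1c(O[Si](C(C)C)(C(C)C)C(C)C)ccc(C(=O)/C=C/N(C)C)c1O | intermediate (not isolated)
21 | 8-[(2R)-2-(tert-butyldimethylsilyloxy)-3-methylbut-3-enyl]-7-(triisopropylsilyloxy)-4H-chromen-4-one | C=C(C)[C@H](O[Si](C)(C)C(C)(C)C)Cc1c(O[Si](C(C)C)(C(C)C)C(C)C)ccc2c1OC=CC2=O | intermediate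
22 | 4-bromophenol | Oc1ccc(Br)cc1 | starting material
23 | 4-bromo-2,6-bis(3-methylbut-2-enyl)phenol | CC(C)=CCc1cc(Br)cc(CC=C(C)C)c1O | intermediate
24 | [4-bromo-2,6-bis(3-methylbut-2-enyl)phenoxy](tert-butyl)dimethylsilane | CC(C)=CCc1cc(Br)cc(CC=C(C)C)c1O[Si](C)(C)C(C)(C)C | intermediate
25 | [4-(tert-butyldimethylsilyloxy)-3,5-bis(3-methylbut-2-enyl)phenyl]lithium | [Li]c1cc(CC=C(C)C)c(O[Si](C)(C)C(C)(C)C)c(CC=C(C)C)c1 | intermediate (not isolated)
26 | lithium [4-(tert-butyldimethylsilyloxy)-3,5-bis(3-methylbut-2-enyl)phenyl]triisopropoxyborate | [Li+].CC(C)O[B-](OC(C)C)(OC(C)C)c1cc(CC=C(C)C)c(O[Si](C)(C)C(C)(C)C)c(CC=C(C)C)c1 | intermediate (not isolated)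
27 | [4-(tert-butyldimethylsilyloxy)-3,5-bis(3-methylbut-2-enyl)phenyl]boronic acid | OB(O)c1cc(CC=C(C)C)c(O[Si](C)(C)C(C)(C)C)c(CC=C(C)C)c1 | intermediate
28 | (2S)-2-[4-(tert-butyldimethylsilyloxy)-3,5-bis(3-methylbut-2-enyl)phenyl]-8-[(2R)-2-(tert-butyldimethylsilyloxy)-3-methylbut-3-enyl]-7-(triisopropylsilyloxy)chroman-4-one | C=C(C)[C@H](O[Si](C)(C)C(C)(C)C)Cc1c(O[Si](C(C)C)(C(C)C)C(C)C)ccc2c1O[C@H](c1cc(CC=C(C)C)c(O[Si](C)(C)C(C)(C)C)c(CC=C(C)C)c1)CC2=O | intermediate
29 | (2S)-7-hydroxy-2-[4-hydroxy-3,5-bis(3-methylbut-2-enyl)phenyl]-8-[(2R)-2-hydroxy-3-methylbut-3-enyl]chroman-4-one | C=C(C)[C@H](O)Cc1c(O)ccc2c1O[C@H](c1cc(CC=C(C)C)c(O)c(CC=C(C)C)c1)CC2=O | target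

## Step count and least certain steps

Total step count: 14. Longest linear sequence: 9 steps (steps 1, 2, 3, 4, 7, 8, 9, 13, 14).

**Step 7 (key step).**
- Most likely to go wrong: loss of the diazo enone before it reaches the alkyne, through dipolar addition of one molecule to the acceptor double bond of another and through light-induced E/Z isomerisation of the enoate, because the ester makes the alkene both a dipolarophile and a chromophore. Interception of the dienylketene by the phenol product is a lesser risk.
- Fallback: it sets out from 9 and removes the ester from the diazo partner.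
  - Commercial 2-(trimethylsilyloxy)buta-1,3-diene is trifluoroacetylated to 6,6,6-trifluorohex-1-ene-3,5-dione F1, which the diazo transfer of step 6 converts into 1-diazobut-3-en-2-one F2.
  - Irradiation of F2 with 9 as in step 7 should give 2-[(2R)-2-(tert-butyldimethylsilyloxy)-3-methylbut-3-enyl]-3-(triisopropylsilyloxy)phenol F3.
  - Casnati–Skattebøl ortho-formylation (MgCl2, Et3N, paraformaldehyde, MeCN, reflux) at the only free ortho position gives 3-[(2R)-2-(tert-butyldimethylsilyloxy)-3-methylbut-3-enyl]-2-hydroxy-4-(triisopropylsilyloxy)benzaldehyde F4.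
  - MeMgBr gives 1-{3-[(2R)-2-(tert-butyldimethylsilyloxy)-3-methylbut-3-enyl]-2-hydroxy-4-(triisopropylsilyloxy)phenyl}ethan-1-ol F5, and MnO2 oxidises this benzylic alcohol to 19, where the route is rejoined.

**Step 6.**
- Most likely to go wrong: oligomerisation of the acceptor alkene during trifluoroacetylation or diazo transfer, or incomplete C-acylation of the cross-conjugated silyl enol ether, because the enoate lowers its nucleophilicity.
- Fallback: it sets out from 11. Bromination with N-bromosuccinimide (THF, −78 °C) gives methyl (E)-5-bromo-4-oxopent-2-enoate F6. Treatment with N,N′-ditosylhydrazine and DBU (THF, 0 °C) displaces bromide and eliminates two sulfinates to give 13.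

**Step 4.**
- Most likely to go wrong: α-deprotonation of the ester with β-elimination of silanolate, or incomplete rearrangement of the carbenoid, because the silyloxy group is β to the carbonyl.
- Fallback: it sets out from 6.
  - i-Bu2AlH (CH2Cl2, −78 °C) gives (R)-3-(tert-butyldimethylsilyloxy)-4-methylpent-4-enal F7.
  - Seyferth–Gilbert homologation with the Ohira–Bestmann reagent (K2CO3, MeOH) gives tert-butyldimethyl{[(3R)-2-methylhex-1-en-5-yn-3-yl]oxy}silane F8.
  - n-BuLi followed by LiOOt-Bu (THF, −78 → 0 °C) oxidises the lithium acetylide to ynolate 8, and i-Pr3SiCl gives 9.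

**Step 8.**
- Most likely to go wrong: sluggish addition to the electron-rich, chelated phenoxide ester, or a second addition followed by Peterson elimination, because enolisation of the α-silyl ketone must outrun further attack.
- Fallback: it sets out from 17. MeNH(OMe)·HCl and i-PrMgCl (THF, −20 → 0 °C) give 3-[(2R)-2-(tert-butyldimethylsilyloxy)-3-methylbut-3-enyl]-2-hydroxy-N-methoxy-N-methyl-4-(triisopropylsilyloxy)benzamide F9, and MeMgBr converts this Weinreb amide into 19.

**Step 13.**
- Most likely to go wrong: insufficient facial selectivity, because the C8 chain and the C7 silyl ether lie near O1 and may disturb the usual fit of the chromone in the catalyst pocket. Protodeboronation of the electron-rich boronic acid is a lesser risk.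
- Fallback: it sets out from 21 and 27 and changes asymmetric catalysis into a resolution.
  - The addition is run to give 28 mixed with its C2 epimer, (2R)-2-[4-(tert-butyldimethylsilyloxy)-3,5-bis(3-methylbut-2-enyl)phenyl]-8-[(2R)-2-(tert-butyldimethylsilyloxy)-3-methylbut-3-enyl]-7-(triisopropylsilyloxy)chroman-4-one F10, if need be with achiral 2,2′-bipyridine as ligand.
  - Noyori asymmetric transfer hydrogenation used as a kinetic resolution (RuCl(TsDPEN)(p-cymene), whichever enantiomer is matched to the 2R series, HCO2H/Et3N, rt) should reduce F10 to the cis-alcohol (2R,4R)-2-[4-(tert-butyldimethylsilyloxy)-3,5-bis(3-methylbut-2-enyl)phenyl]-8-[(2R)-2-(tert-butyldimethylsilyloxy)-3-methylbut-3-enyl]-7-(triisopropylsilyloxy)chroman-4-ol F11 and leave 28.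
  - Chromatography separates ketone from alcohol and returns the route to 28.

**Step 10.**
- Most likely to go wrong: competing O-alkylation and incomplete or excessive C-alkylation, because the phenoxide is an ambident nucleophile.
- Fallback: it sets out from 22.
  - Iodination (I2, H2O2, H2O) gives 4-bromo-2,6-diiodophenol F12, and silylation (t-BuMe2SiCl, imidazole) gives (4-bromo-2,6-diiodophenoxy)(tert-butyl)dimethylsilane F13.
  - Two rounds of iodine–magnesium exchange (i-PrMgCl·LiCl, THF, −40 °C), each followed by CuBr·SMe2-catalysed coupling with prenyl bromide, place the prenyl groups regiospecifically and give 24.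

## Further compounds

F1 | step 7 | 6,6,6-trifluorohex-1-ene-3,5-dione | C=CC(=O)CC(=O)C(F)(F)F
F2 | step 7 | 1-diazobut-3-en-2-one | C=CC(=O)C=[N+]=[N-]
F3 | step 7 | 2-[(2R)-2-(tert-butyldimethylsilyloxy)-3-methylbut-3-enyl]-3-(triisopropylsilyloxy)phenol | C=C(C)[C@H](O[Si](C)(C)C(C)(C)C)Cc1c(O[Si](C(C)C)(C(C)C)C(C)C)cccc1O
F4 | step 7 | 3-[(2R)-2-(tert-butyldimethylsilyloxy)-3-methylbut-3-enyl]-2-hydroxy-4-(triisopropylsilyloxy)benzaldehyde | C=C(C)[C@H](O[Si](C)(C)C(C)(C)C)Cc1c(O[Si](C(C)C)(C(C)C)C(C)C)ccc(C=O)c1O
F5 | step 7 | 1-{3-[(2R)-2-(tert-butyldimethylsilyloxy)-3-methylbut-3-enyl]-2-hydroxy-4-(triisopropylsilyloxy)phenyl}ethan-1-ol | C=C(C)[C@H](O[Si](C)(C)C(C)(C)C)Cc1c(O[Si](C(C)C)(C(C)C)C(C)C)ccc(C(C)O)c1O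
F6 | step 6 | methyl (E)-5-bromo-4-oxopent-2-enoate | COC(=O)/C=C/C(=O)CBr
F7 | step 4 | (R)-3-(tert-butyldimethylsilyloxy)-4-methylpent-4-enal | C=C(C)[C@H](O[Si](C)(C)C(C)(C)C)CC=O
F8 | step 4 | tert-butyldimethyl{[(3R)-2-methylhex-1-en-5-yn-3-yl]oxy}silane | C=C(C)[C@H](O[Si](C)(C)C(C)(C)C)CC#C
F9 | step 8 | 3-[(2R)-2-(tert-butyldimethylsilyloxy)-3-methylbut-3-enyl]-2-hydroxy-N-methoxy-N-methyl-4-(triisopropylsilyloxy)benzamide | C=C(C)[C@H](O[Si](C)(C)C(C)(C)C)Cc1c(O[Si](C(C)C)(C(C)C)C(C)C)ccc(C(=O)N(C)OC)c1O
F10 | step 13 | (2R)-2-[4-(tert-butyldimethylsilyloxy)-3,5-bis(3-methylbut-2-enyl)phenyl]-8-[(2R)-2-(tert-butyldimethylsilyloxy)-3-methylbut-3-enyl]-7-(triisopropylsilyloxy)chroman-4-one | C=C(C)[C@H](O[Si](C)(C)C(C)(C)C)Cc1c(O[Si](C(C)C)(C(C)C)C(C)C)ccc2c1O[C@@H](c1cc(CC=C(C)C)c(O[Si](C)(C)C(C)(C)C)c(CC=C(C)C)c1)CC2=O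
F11 | step 13 | (2R,4R)-2-[4-(tert-butyldimethylsilyloxy)-3,5-bis(3-methylbut-2-enyl)phenyl]-8-[(2R)-2-(tert-butyldimethylsilyloxy)-3-methylbut-3-enyl]-7-(triisopropylsilyloxy)chroman-4-ol | C=C(C)[C@H](O[Si](C)(C)C(C)(C)C)Cc1c(O[Si](C(C)C)(C(C)C)C(C)C)ccc2c1O[C@@H](c1cc(CC=C(C)C)c(O[Si](C)(C)C(C)(C)C)c(CC=C(C)C)c1)C[C@H]2O
F12 | step 10 | 4-bromo-2,6-diiodophenol | Oc1c(I)cc(Br)cc1I
F13 | step 10 | (4-bromo-2,6-diiodophenoxy)(tert-butyl)dimethylsilane | CC(C)(C)[Si](C)(C)Oc1c(I)cc(Br)cc1I
A1 | alternative 1 | (2S)-5-iodo-2-[4-(methoxymethoxy)-3,5-bis(3-methylbut-2-enyl)phenyl]-2,3-dihydro-4H-pyran-4-one | O=C1C[C@@H](c2cc(CC=C(C)C)c(OCOC)c(CC=C(C)C)c2)OC=C1I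
A2 | alternative 1 | tert-butyl{[(3R,5Z,7E)-8-methoxy-2-methyl-6-(trimethylsilyloxy)octa-1,5,7-trien-3-yl]oxy}dimethylsilane | CO/C=C/C(O[Si](C)(C)C)=C/C[C@@H](O[Si](C)(C)C(C)(C)C)C(C)=C
A3 | alternative 1 | (2S)-8-[(2R)-2-(tert-butyldimethylsilyloxy)-3-methylbut-3-enyl]-7-hydroxy-2-[4-(methoxymethoxy)-3,5-bis(3-methylbut-2-enyl)phenyl]chroman-4-one | C=C(C)[C@H](O[Si](C)(C)C(C)(C)C)Cc1c(O)ccc2c1O[C@H](c1cc(CC=C(C)C)c(OCOC)c(CC=C(C)C)c1)CC2=O
A4 | alternative 2 | 2-[(2R)-2-(tert-butyldimethylsilyloxy)-3-methylbut-3-enyl]-6-iodo-3-(methoxymethoxy)phenol | C=C(C)[C@H](O[Si](C)(C)C(C)(C)C)Cc1c(OCOC)ccc(I)c1O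
A5 | alternative 2 | carbon monoxide | [C-]#[O+]
A6 | alternative 2 | 5-ethynyl-2-(methoxymethoxy)-1,3-bis(3-methylbut-2-enyl)benzene | C#Cc1cc(CC=C(C)C)c(OCOC)c(CC=C(C)C)c1
A7 | alternative 2 | 8-[(2R)-2-(tert-butyldimethylsilyloxy)-3-methylbut-3-enyl]-7-(methoxymethoxy)-2-[4-(methoxymethoxy)-3,5-bis(3-methylbut-2-enyl)phenyl]-4H-chromen-4-one | C=C(C)[C@H](O[Si](C)(C)C(C)(C)C)Cc1c(OCOC)ccc2c1OC(c1cc(CC=C(C)C)c(OCOC)c(CC=C(C)C)c1)=CC2=O
A8 | alternative 3 | 2-diazo-1-{4-(tert-butyldimethylsilyloxy)-2-{[4-(tert-butyldimethylsilyloxy)-3,5-bis(3-methylbut-2-enyl)phenyl]methoxy}-3-[(2R)-2-(tert-butyldimethylsilyloxy)-3-methylbut-3-enyl]phenyl}ethan-1-one | C=C(C)[C@H](O[Si](C)(C)C(C)(C)C)Cc1c(O[Si](C)(C)C(C)(C)C)ccc(C(=O)C=[N+]=[N-])c1OCc1cc(CC=C(C)C)c(O[Si](C)(C)C(C)(C)C)c(CC=C(C)C)c1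
A9 | alternative 3 | (2S)-7-(tert-butyldimethylsilyloxy)-2-[4-(tert-butyldimethylsilyloxy)-3,5-bis(3-methylbut-2-enyl)phenyl]-8-[(2R)-2-(tert-butyldimethylsilyloxy)-3-methylbut-3-enyl]chroman-4-one | C=C(C)[C@H](O[Si](C)(C)C(C)(C)C)Cc1c(O[Si](C)(C)C(C)(C)C)ccc2c1O[C@H](c1cc(CC=C(C)C)c(O[Si](C)(C)C(C)(C)C)c(CC=C(C)C)c1)CC2=O
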